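**Retrosynthetic overview**
1. The ring oxirane and the C5 ketone come last: hydroxyl-directed epoxidation of ring allylic alcohol 16, then oxidation; both angelates are put on diol 14 in one operation.
2. C6–O comes from enolate hydroxylation anti to the C1 side chain; the side-chain oxirane from SN2 closure of a C10 sulfonate; the C8 carbinol from 1,3-anti directed reduction of β-hydroxy enone 9, so C10 controls C8.
3. Key disconnection C8–C9: electroreductive nickel-catalysed coupling of 10-chlorocarvone 5 with the terminal carbon of epoxide 3; C8 is oxidised afterwards (SeO2, then MnO2).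
4. Building blocks: (R)-carvone (ring carbons and C1) and methyl (S)-glycidate (C10).
5. Ring order: the cyclohexane ring is bought, the side-chain oxirane is closed second, the ring oxirane is formed last.

Labels used throughout (assumed for clarity): ring C1 carries the side chain, C4 the methyl group, C5 is the carbonyl carbon, C6 the oxygenated carbon beside it; side chain C7(=CH2)–C8–C9–C10–C11.

**Step 1**
Reactants: 1 methyl (2S)-oxirane-2-carboxylate
Product: 3 2-[(2S)-oxiran-2-yl]propan-2-ol, via epoxy methyl ketone 2 (not isolated)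
Conditions: MeMgBr (2.2 equiv), THF, −78 → −40 °C; H2O
Reagents that add atoms: methylmagnesium bromide C[Mg]Br
Why: Double Grignard addition to the ester (through the methyl ketone) is faster than oxirane opening at low temperature and does not touch the stereocentre, which is bought with 1.

**Step 2**
Reactants: 4 (R)-carvone
Product: 5 (5R)-5-(3-chloroprop-1-en-2-yl)-2-methylcyclohex-2-en-1-one
Conditions: Ca(OCl)2, CO2 (dry ice), CH2Cl2/H2O, 0 °C
Reagents that add atoms: calcium hypochlorite [Ca+2].[O-]Cl.[O-]Cl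
Why: Ene-type allylic chlorination by hypochlorous acid made in the flask converts the electron-rich isopropenyl group, not the enone alkene, into the 2-(chloromethyl)allyl group (a literature reaction of carvone); C1 is untouched.

**Step 3**
Reactants: 5 (5R)-5-(3-chloroprop-1-en-2-yl)-2-methylcyclohex-2-en-1-one; 3 2-[(2S)-oxiran-2-yl]propan-2-ol (1.5 equiv)
Product: 7 (5R)-5-[(5S)-5,6-dihydroxy-6-methylhept-1-en-2-yl]-2-methylcyclohex-2-en-1-one, via iodohydrin 6 (not isolated)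
Conditions: NiBr2·glyme (10 mol %), 4,4′-di-tert-butyl-2,2′-bipyridine (12 mol %), NaI (0.5 equiv), Et3N·HCl (1.2 equiv), Bu4NBF4, DMA, 25 °C, divided cell, carbon-felt cathode, Zn anode, 4 mA, 2.5 F/mol, 5 added over 4 h
Reagents that add atoms: none
Why: Proposed new method: electroreductive nickel-catalysed ring-opening allylation of a terminal epoxide, in which iodide and Et3N·HCl open 3 at the unhindered CH2 to iodohydrin 6 (C10–O bond and configuration kept), zerovalent nickel inserts into the C–Cl bond of 5 to give a 2-substituted allyl complex of divalent nickel whose two termini are identical (one constitutional product), monovalent nickel abstracts iodine from 6, the β-hydroxyalkyl radical is captured at nickel and reductive elimination forms C8–C9 while the cathode closes the cycle; the unactivated exo-methylene is no radical trap, and direct radical addition to 5 with loss of chloride would give the same product; the closest known reaction types are nickel-catalysed cross-electrophile coupling of epoxides with aryl halides under iodide co-catalysis and nickel-catalysed reductive allylation of alkyl halides with metal-powder reductants.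

**Step 4**
Reactants: 7 (5R)-5-[(5S)-5,6-dihydroxy-6-methylhept-1-en-2-yl]-2-methylcyclohex-2-en-1-one
Product: 9 (5R)-5-[(5S)-5,6-dihydroxy-6-methyl-3-oxohept-1-en-2-yl]-2-methylcyclohex-2-en-1-one, via allylic alcohol 8 (not isolated)
Conditions: SeO2 (0.5 equiv), t-BuOOH (3 equiv), CH2Cl2, 25 °C; aqueous Na2S2O3 wash; then activated MnO2 (15 equiv), CH2Cl2, 25 °C; crude 9 used at once
Reagents that add atoms: selenium dioxide O=[Se]=O (oxygen carrier); tert-butyl hydroperoxide CC(C)(C)OO (terminal oxygen source)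
Why: Riley-type allylic oxidation (ene reaction, then 2,3-sigmatropic shift) attacks the only electron-rich alkene at its allylic CH2 (C8) in preference to the C1 methine, as with β-pinene, and MnO2 then oxidises only the allylic alcohol, so both C8 epimers converge on the enone and no stereocentre is set.

**Step 5**
Reactants: 9 (5R)-5-[(5S)-5,6-dihydroxy-6-methyl-3-oxohept-1-en-2-yl]-2-methylcyclohex-2-en-1-one
Product: 10 (5R)-2-methyl-5-[(3S,5S)-3,5,6-trihydroxy-6-methylhept-1-en-2-yl]cyclohex-2-en-1-one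
Conditions: Me4NBH(OAc)3 (5 equiv), MeCN/AcOH 1:1, −30 °C
Reagents that add atoms: none
Why: Evans–Saksena reduction, in which the C10 hydroxyl exchanges onto boron and hydride is delivered intramolecularly through a chair transition state, gives the 1,3-anti diol, so C8 (S) is set by C10; the ring enone has no β-hydroxyl and is not reduced.

**Step 6**
Reactants: 10 (5R)-2-methyl-5-[(3S,5S)-3,5,6-trihydroxy-6-methylhept-1-en-2-yl]cyclohex-2-en-1-one
Product: 12 (5R)-5-{(3S)-4-[(2R)-3,3-dimethyloxiran-2-yl]-3-hydroxybut-1-en-2-yl}-2-methylcyclohex-2-en-1-one, via secondary tosylate 11 (not isolated)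
Conditions: Bu2SnO (10 mol %), TsCl (1.1 equiv), Et3N (1.5 equiv), CH2Cl2, 0 → 25 °C; then K2CO3, MeOH, 0 °C
Reagents that add atoms: none
Why: Tin-acetal catalysis activates only the vicinal diol and sulfonylates its secondary oxygen, and the tertiary alkoxide then closes the oxirane by intramolecular SN2 (Williamson-type) displacement with inversion at C10, which turns the 1,3-anti diol into the required syn hydroxy epoxide with (10R).

**Step 7**
Reactants: 12 (5R)-5-{(3S)-4-[(2R)-3,3-dimethyloxiran-2-yl]-3-hydroxybut-1-en-2-yl}-2-methylcyclohex-2-en-1-one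
Product: 14 (5S,6S)-5-{(3S)-4-[(2R)-3,3-dimethyloxiran-2-yl]-3-hydroxybut-1-en-2-yl}-6-hydroxy-2-methylcyclohex-2-en-1-one, via dilithium enolate 13 (not isolated)
Conditions: LiN(SiMe3)2 (2.3 equiv), THF, −78 °C; then racemic 2-(phenylsulfonyl)-3-phenyloxaziridine, −78 °C; AcOH
Reagents that add atoms: 2-(phenylsulfonyl)-3-phenyloxaziridine O=S(=O)(N1OC1c1ccccc1)c1ccccc1
Why: Kinetic α′-deprotonation of the cross-conjugated enone (after the C8 alkoxide) and Davis enolate hydroxylation with the racemic oxaziridine take place anti to the neighbouring C1 side chain, giving the trans C6 alcohol as known for carvone.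

**Step 8**
Reactants: 14 (5S,6S)-5-{(3S)-4-[(2R)-3,3-dimethyloxiran-2-yl]-3-hydroxybut-1-en-2-yl}-6-hydroxy-2-methylcyclohex-2-en-1-one
Product: 15 (1S,6S)-6-{(3S)-4-[(2R)-3,3-dimethyloxiran-2-yl]-3-[(2Z)-2-methylbut-2-enoyloxy]but-1-en-2-yl}-3-methyl-2-oxocyclohex-3-en-1-yl (2Z)-2-methylbut-2-enoate
Conditions: angelic acid (3 equiv), 2,4,6-trichlorobenzoyl chloride (3 equiv), Et3N (6 equiv), PhMe, 25 °C; then 14, 75 °C
Reagents that add atoms: angelic acid C/C=C(/C)C(O)=O
Why: Yamaguchi-type esterification through the preformed mixed 2,4,6-trichlorobenzoic anhydride acylates both secondary hydroxyls without nucleophile-induced Z to E isomerisation of the angelate; no stereocentre is affected.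

**Step 9**
Reactants: 15 (1S,6S)-6-{(3S)-4-[(2R)-3,3-dimethyloxiran-2-yl]-3-[(2Z)-2-methylbut-2-enoyloxy]but-1-en-2-yl}-3-methyl-2-oxocyclohex-3-en-1-yl (2Z)-2-methylbut-2-enoate
Product: 16 (1S,2S,6S)-6-{(3S)-4-[(2R)-3,3-dimethyloxiran-2-yl]-3-[(2Z)-2-methylbut-2-enoyloxy]but-1-en-2-yl}-2-hydroxy-3-methylcyclohex-3-en-1-yl (2Z)-2-methylbut-2-enoate
Conditions: NaBH4, CeCl3·7H2O, MeOH, −78 °C
Reagents that add atoms: none
Why: Luche 1,2-reduction by axial hydride attack on the half-chair with the C1 and C6 substituents equatorial gives the equatorial C5 alcohol, trans to the C6 ester and cis to the C1 side chain, as in the reduction of carvone to cis-carveol.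

**Step 10**
Reactants: 16 (1S,2S,6S)-6-{(3S)-4-[(2R)-3,3-dimethyloxiran-2-yl]-3-[(2Z)-2-methylbut-2-enoyloxy]but-1-en-2-yl}-2-hydroxy-3-methylcyclohex-3-en-1-yl (2Z)-2-methylbut-2-enoate
Product: 17 (1R,2R,3S,4S,6S)-4-{(3S)-4-[(2R)-3,3-dimethyloxiran-2-yl]-3-[(2Z)-2-methylbut-2-enoyloxy]but-1-en-2-yl}-2-hydroxy-1-methyl-7-oxabicyclo[4.1.0]heptan-3-yl (2Z)-2-methylbut-2-enoate
Conditions: VO(acac)2 (5 mol %), t-BuOOH (1.5 equiv), CH2Cl2, 0 → 25 °C
Reagents that add atoms: tert-butyl hydroperoxide CC(C)(C)OO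
Why: Hydroxyl-directed epoxidation (Sharpless vanadium/t-BuOOH system) delivers oxygen to the ring alkene on the face of the C5 hydroxyl, cis to the side chain and trans to the C6 ester (the face that nucleophilic epoxidation of the enone does not give); the exo-methylene and angelate alkenes have no free allylic hydroxyl and stay intact.

**Step 11**
Reactants: 17 (1R,2R,3S,4S,6S)-4-{(3S)-4-[(2R)-3,3-dimethyloxiran-2-yl]-3-[(2Z)-2-methylbut-2-enoyloxy]but-1-en-2-yl}-2-hydroxy-1-methyl-7-oxabicyclo[4.1.0]heptan-3-yl (2Z)-2-methylbut-2-enoate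
Product: 18 (1S,3S,4S,6S)-4-{(3S)-4-[(2R)-3,3-dimethyloxiran-2-yl]-3-[(2Z)-2-methylbut-2-enoyloxy]but-1-en-2-yl}-1-methyl-2-oxo-7-oxabicyclo[4.1.0]heptan-3-yl (2Z)-2-methylbut-2-enoate (CNP0247177.2)
Conditions: Dess–Martin periodinane, NaHCO3, CH2Cl2, 25 °C
Reagents that add atoms: none
Why: Dess–Martin oxidation of the hindered secondary alcohol under buffered conditions gives the ketone without epimerising C6 and leaves both oxiranes and both angelates intact.

**Compound list**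
1 | methyl (2S)-oxirane-2-carboxylate (methyl (S)-glycidate) | COC(=O)[C@@H]1CO1 | starting material
2 | 1-[(2S)-oxiran-2-yl]ethan-1-one | CC(=O)[C@@H]1CO1 | intermediate (not isolated)
3 | 2-[(2S)-oxiran-2-yl]propan-2-ol | CC(C)(O)[C@@H]1CO1 | intermediate
4 | (R)-carvone, (5R)-2-methyl-5-(prop-1-en-2-yl)cyclohex-2-en-1-one | C=C(C)[C@@H]1CC=C(C)C(=O)C1 | starting material
5 | (5R)-5-(3-chloroprop-1-en-2-yl)-2-methylcyclohex-2-en-1-one (10-chlorocarvone) | C=C(CCl)[C@@H]1CC=C(C)C(=O)C1 | intermediate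
6 | (2R)-1-iodo-3-methylbutane-2,3-diol | IC[C@H](O)C(C)(C)O | intermediate (not isolated)
7 | (5R)-5-[(5S)-5,6-dihydroxy-6-methylhept-1-en-2-yl]-2-methylcyclohex-2-en-1-one | C=C(CC[C@H](O)C(C)(C)O)[C@@H]1CC=C(C)C(=O)C1 | intermediate
8 | (5R)-2-methyl-5-[(3RS,5S)-3,5,6-trihydroxy-6-methylhept-1-en-2-yl]cyclohex-2-en-1-one (both C8 epimers) | C=C(C(O)C[C@H](O)C(C)(C)O)[C@@H]1CC=C(C)C(=O)C1 | intermediate (not isolated)
9 | (5R)-5-[(5S)-5,6-dihydroxy-6-methyl-3-oxohept-1-en-2-yl]-2-methylcyclohex-2-en-1-one | C=C(C(=O)C[C@H](O)C(C)(C)O)[C@@H]1CC=C(C)C(=O)C1 | intermediate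
10 | (5R)-2-methyl-5-[(3S,5S)-3,5,6-trihydroxy-6-methylhept-1-en-2-yl]cyclohex-2-en-1-one | C=C([C@H](C[C@H](O)C(C)(C)O)O)[C@@H]1CC=C(C)C(=O)C1 | intermediate
11 | (3S,5S)-3,6-dihydroxy-6-methyl-2-[(1R)-4-methyl-5-oxocyclohex-3-en-1-yl]hept-1-en-5-yl 4-methylbenzenesulfonate | C=C([C@H](C[C@H](OS(=O)(=O)c2ccc(C)cc2)C(C)(C)O)O)[C@@H]1CC=C(C)C(=O)C1 | intermediate (not isolated)
12 | (5R)-5-{(3S)-4-[(2R)-3,3-dimethyloxiran-2-yl]-3-hydroxybut-1-en-2-yl}-2-methylcyclohex-2-en-1-one | C=C([C@H](C[C@H]1OC1(C)C)O)[C@@H]1CC=C(C)C(=O)C1 | intermediate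
13 | dilithium salt of 12 (C8 alkoxide and C5–C6 enolate) | C=C([C@H](C[C@H]1OC1(C)C)[O-])[C@@H]1CC=C(C)C([O-])=C1.[Li+].[Li+] | intermediate (not isolated)
14 | (5S,6S)-5-{(3S)-4-[(2R)-3,3-dimethyloxiran-2-yl]-3-hydroxybut-1-en-2-yl}-6-hydroxy-2-methylcyclohex-2-en-1-one | C=C([C@H](C[C@H]1OC1(C)C)O)[C@@H]1CC=C(C)C(=O)[C@H]1O | intermediate
15 | (1S,6S)-6-{(3S)-4-[(2R)-3,3-dimethyloxiran-2-yl]-3-[(2Z)-2-methylbut-2-enoyloxy]but-1-en-2-yl}-3-methyl-2-oxocyclohex-3-en-1-yl (2Z)-2-methylbut-2-enoate | C=C([C@H](C[C@H]1OC1(C)C)OC(=O)/C(C)=C\C)[C@@H]1CC=C(C)C(=O)[C@H]1OC(=O)/C(C)=C\C | intermediate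
16 | (1S,2S,6S)-6-{(3S)-4-[(2R)-3,3-dimethyloxiran-2-yl]-3-[(2Z)-2-methylbut-2-enoyloxy]but-1-en-2-yl}-2-hydroxy-3-methylcyclohex-3-en-1-yl (2Z)-2-methylbut-2-enoate | C=C([C@H](C[C@H]1OC1(C)C)OC(=O)/C(C)=C\C)[C@@H]1CC=C(C)[C@H](O)[C@H]1OC(=O)/C(C)=C\C | intermediate
17 | (1R,2R,3S,4S,6S)-4-{(3S)-4-[(2R)-3,3-dimethyloxiran-2-yl]-3-[(2Z)-2-methylbut-2-enoyloxy]but-1-en-2-yl}-2-hydroxy-1-methyl-7-oxabicyclo[4.1.0]heptan-3-yl (2Z)-2-methylbut-2-enoate | C=C([C@H](C[C@H]1OC1(C)C)OC(=O)/C(C)=C\C)[C@@H]1C[C@@H]2O[C@]2(C)[C@H](O)[C@H]1OC(=O)/C(C)=C\C | intermediate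
18 | (1S,3S,4S,6S)-4-{(3S)-4-[(2R)-3,3-dimethyloxiran-2-yl]-3-[(2Z)-2-methylbut-2-enoyloxy]but-1-en-2-yl}-1-methyl-2-oxo-7-oxabicyclo[4.1.0]heptan-3-yl (2Z)-2-methylbut-2-enoate | C=C([C@H](C[C@H]1OC1(C)C)OC(=O)/C(C)=C\C)[C@@H]1C[C@@H]2O[C@]2(C)C(=O)[C@H]1OC(=O)/C(C)=C\C | target

**Step count and risks**
Total: 11 steps. Longest linear sequence: 10 steps (4 to 18, steps 2–11); step 1 makes the second fragment.

The three steps most likely to fail:

Step 3 (the new coupling). Allyl–allyl homocoupling of 5 at nickel and cathodic reduction of the enone compete with the cross-coupling. The fallback uses known chemistry, sets out from 5 and 3 and returns at 7. Epoxide 3 is opened with LiI and AcOH in THF and iodohydrin 6 is isolated. Chloride 5 is stannylated with Bu3SnSnBu3 and Pd(PPh3)4 (THF, 60 °C) to the allylstannane (5R)-2-methyl-5-[3-(tributylstannyl)prop-1-en-2-yl]cyclohex-2-en-1-one F1. Keck radical allylation of 6 with F1 (AIBN, PhH, 80 °C) then gives 7 by a tin-mediated chain transfer of the symmetrical allyl group, with no nickel and no electrolysis.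

Step 6 (selective sulfonylation of the secondary C10 hydroxyl beside a tertiary one, with the allylic C8 hydroxyl free). If C8 is sulfonylated as well, a protecting-group route is used; it sets out from 10 and returns at 12. 2,2-Dimethoxypropane and pyridinium tosylate give the five-membered acetonide (5R)-5-{(3S)-3-hydroxy-4-[(4S)-2,2,5,5-tetramethyl-1,3-dioxolan-4-yl]but-1-en-2-yl}-2-methylcyclohex-2-en-1-one F2 (the 1,3-anti diol does not form a six-membered acetal readily). TBSCl and imidazole give the C8 silyl ether (5R)-5-{(3S)-3-[(tert-butyldimethylsilyl)oxy]-4-[(4S)-2,2,5,5-tetramethyl-1,3-dioxolan-4-yl]but-1-en-2-yl}-2-methylcyclohex-2-en-1-one F3. Aqueous AcOH frees the diol (5R)-5-{(3S,5S)-3-[(tert-butyldimethylsilyl)oxy]-5,6-dihydroxy-6-methylhept-1-en-2-yl}-2-methylcyclohex-2-en-1-one F4. MsCl and Et3N give the mesylate (3S,5S)-3-[(tert-butyldimethylsilyl)oxy]-6-hydroxy-6-methyl-2-[(1R)-4-methyl-5-oxocyclohex-3-en-1-yl]hept-1-en-5-yl methanesulfonate F5. K2CO3 in MeOH closes it to the silyl-protected epoxide (5R)-5-{(3S)-3-[(tert-butyldimethylsilyl)oxy]-4-[(2R)-3,3-dimethyloxiran-2-yl]but-1-en-2-yl}-2-methylcyclohex-2-en-1-one F6, and Bu4NF gives 12.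

Step 7 (hydroxylation of an unprotected hydroxy enone as its dianion; the trans:cis ratio and aldol-type addition to the sulfonylimine by-product are the concerns). The fallback is a Rubottom oxidation; it sets out from 12 and returns at 14. TMSOTf and Et3N (CH2Cl2, −78 → 0 °C) give the bis-silylated 2-silyloxy-1,3-diene trimethyl({(6R)-6-{(3S)-4-[(2R)-3,3-dimethyloxiran-2-yl]-3-[(trimethylsilyl)oxy]but-1-en-2-yl}-3-methylcyclohexa-1,3-dien-2-yl}oxy)silane F7. Dimethyldioxirane in acetone at −78 °C epoxidises the silyl enol ether double bond anti to the side chain, and silyl migration gives (5S,6S)-5-{(3S)-4-[(2R)-3,3-dimethyloxiran-2-yl]-3-[(trimethylsilyl)oxy]but-1-en-2-yl}-2-methyl-6-[(trimethylsilyl)oxy]cyclohex-2-en-1-one F8. Citric acid in MeOH removes both silyl groups to give 14.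

**Further compounds**
F1 | step 3 | (5R)-2-methyl-5-[3-(tributylstannyl)prop-1-en-2-yl]cyclohex-2-en-1-one | C=C(C[Sn](CCCC)(CCCC)CCCC)[C@@H]1CC=C(C)C(=O)C1
F2 | step 6 | (5R)-5-{(3S)-3-hydroxy-4-[(4S)-2,2,5,5-tetramethyl-1,3-dioxolan-4-yl]but-1-en-2-yl}-2-methylcyclohex-2-en-1-one | C=C([C@H](C[C@@H]1OC(C)(C)OC1(C)C)O)[C@@H]2CC=C(C)C(=O)C2
F3 | step 6 | (5R)-5-{(3S)-3-[(tert-butyldimethylsilyl)oxy]-4-[(4S)-2,2,5,5-tetramethyl-1,3-dioxolan-4-yl]but-1-en-2-yl}-2-methylcyclohex-2-en-1-one | C=C([C@H](C[C@@H]1OC(C)(C)OC1(C)C)O[Si](C)(C)C(C)(C)C)[C@@H]2CC=C(C)C(=O)C2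
F4 | step 6 | (5R)-5-{(3S,5S)-3-[(tert-butyldimethylsilyl)oxy]-5,6-dihydroxy-6-methylhept-1-en-2-yl}-2-methylcyclohex-2-en-1-one | C=C([C@H](C[C@H](O)C(C)(C)O)O[Si](C)(C)C(C)(C)C)[C@@H]1CC=C(C)C(=O)C1
F5 | step 6 | (3S,5S)-3-[(tert-butyldimethylsilyl)oxy]-6-hydroxy-6-methyl-2-[(1R)-4-methyl-5-oxocyclohex-3-en-1-yl]hept-1-en-5-yl methanesulfonate | C=C([C@H](C[C@H](OS(C)(=O)=O)C(C)(C)O)O[Si](C)(C)C(C)(C)C)[C@@H]1CC=C(C)C(=O)C1
F6 | step 6 | (5R)-5-{(3S)-3-[(tert-butyldimethylsilyl)oxy]-4-[(2R)-3,3-dimethyloxiran-2-yl]but-1-en-2-yl}-2-methylcyclohex-2-en-1-one | C=C([C@H](C[C@H]1OC1(C)C)O[Si](C)(C)C(C)(C)C)[C@@H]2CC=C(C)C(=O)C2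
F7 | step 7 | trimethyl({(6R)-6-{(3S)-4-[(2R)-3,3-dimethyloxiran-2-yl]-3-[(trimethylsilyl)oxy]but-1-en-2-yl}-3-methylcyclohexa-1,3-dien-2-yl}oxy)silane | C=C([C@H](C[C@H]1OC1(C)C)O[Si](C)(C)C)[C@@H]2CC=C(C)C(O[Si](C)(C)C)=C2
F8 | step 7 | (5S,6S)-5-{(3S)-4-[(2R)-3,3-dimethyloxiran-2-yl]-3-[(trimethylsilyl)oxy]but-1-en-2-yl}-2-methyl-6-[(trimethylsilyl)oxy]cyclohex-2-en-1-one | C=C([C@H](C[C@H]1OC1(C)C)O[Si](C)(C)C)[C@@H]2CC=C(C)C(=O)[C@H]2O[Si](C)(C)C
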